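**Retrosynthetic overview**
1. The C3–C1' bond and ring C are made together at the end: chalcone 13 (ring B on Cβ) undergoes an oxidative 1,2-shift of ring B from Cβ (future C2) to Cα (future C3), followed in the same flask by O1–C2 closure and loss of the three MOM groups.
2. Enabling feature: C1' of ring B is para to the C4' methoxy oxygen and ortho to the C2' oxygen, so it can bridge as a stabilised phenonium ion. C3 is the α-carbon of the C4 ketone and can carry an iodane leaving group, C2 keeps an oxygen that stabilises the cation left behind, and the ring-A oxygen (future O1) is free to close the pyranone.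
3. Chalcone 13 comes from a Claisen–Schmidt condensation of acetophenone 11 (ring A) with benzaldehyde 9 (ring B).
4. Aldehyde 9 comes from 2,3,4-trihydroxybenzaldehyde by 4-O-prenylation, MOM capping of O-2/O-3, aromatic Claisen rearrangement (places the 1,1-dimethylallyl group at C5') and O-methylation.
5. Ring order: benzene rings A and B are bought; the pyranone ring C is the only ring formed, last, in step 7.

Key step: step 7

Remark: the target has no stereocentre and no stereogenic axis (it is achiral), so no enantiocontrol is needed. The only transient stereo-elements are the E-alkene of 13 and the racemic centres of 6, 12 and 14, all of which disappear.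

**Step 1**
Reactants: 1 2,3,4-trihydroxybenzaldehyde; 2 prenyl bromide (1-bromo-3-methylbut-2-ene)
Product: 3 2,3-dihydroxy-4-[(3-methylbut-2-en-1-yl)oxy]benzaldehyde
Conditions: NaHCO3 (1.2 equiv), 2 (1.05 equiv), DMF, 40 °C, N2
Reagents that add atoms: prenyl bromide, CC(C)=CCBr
Why: Williamson etherification of the mono-phenoxide; the 4-OH (para to the formyl group and not hydrogen-bonded to it) is the most acidic and most accessible oxygen, so one equivalent of a weak base should alkylate O-4 selectively, and no stereocentre is formed.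

**Step 2**
Reactants: 3 2,3-dihydroxy-4-[(3-methylbut-2-en-1-yl)oxy]benzaldehyde; 4 chloromethyl methyl ether (MOMCl)
Product: 5 2,3-bis(methoxymethoxy)-4-[(3-methylbut-2-en-1-yl)oxy]benzaldehyde
Conditions: NaH (2.4 equiv), MOMCl (2.4 equiv), DMF, 0 °C to rt
Reagents that add atoms: chloromethyl methyl ether, COCCl
Why: Exhaustive O-alkylation of the catechol dianion (MOM acetal protection), with NaH strong enough to break the O-2–H···O=C hydrogen bond, while the aldehyde and the prenyl ether are inert to these conditions.

**Step 3**
Reactants: 5 2,3-bis(methoxymethoxy)-4-[(3-methylbut-2-en-1-yl)oxy]benzaldehyde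
Product: 7 4-hydroxy-2,3-bis(methoxymethoxy)-5-(2-methylbut-3-en-2-yl)benzaldehyde, via Claisen dienone 6 (not isolated)
Conditions: Eu(fod)3 (10 mol %), CHCl3, 60 °C, sealed tube
Reagents that add atoms: none
Why: Lewis-acid-catalysed aromatic Claisen ([3,3]-sigmatropic) rearrangement in which the allyl unit bonds through its tertiary carbon to the only free ortho carbon (C5) and dienone 6 tautomerises to the phenol; the mild temperature should suppress the abnormal Claisen pathway and ring closure onto the new phenol, and no stereocentre remains.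

**Step 4**
Reactants: 7 4-hydroxy-2,3-bis(methoxymethoxy)-5-(2-methylbut-3-en-2-yl)benzaldehyde; 8 iodomethane
Product: 9 4-methoxy-2,3-bis(methoxymethoxy)-5-(2-methylbut-3-en-2-yl)benzaldehyde
Conditions: MeI (1.5 equiv), K2CO3, DMF, rt
Reagents that add atoms: iodomethane, CI
Why: Williamson methylation of a phenol made acidic by the para-formyl group; the small electrophile should reach the oxygen flanked by the OMOM and tert-alkyl groups, and MOM ethers, aldehyde and alkene are unaffected.

**Step 5**
Reactants: 10 2,4-dihydroxyacetophenone; 4 chloromethyl methyl ether (MOMCl)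
Product: 11 1-[2-hydroxy-4-(methoxymethoxy)phenyl]ethan-1-one
Conditions: MOMCl (1.1 equiv), K2CO3, acetone, rt
Reagents that add atoms: chloromethyl methyl ether, COCCl
Why: Selective Williamson-type MOM protection; the 2-OH is locked in a hydrogen bond to the ketone and stays free under mild carbonate conditions, so only O-4 should react.

**Step 6**
Reactants: 9 4-methoxy-2,3-bis(methoxymethoxy)-5-(2-methylbut-3-en-2-yl)benzaldehyde; 11 1-[2-hydroxy-4-(methoxymethoxy)phenyl]ethan-1-one
Product: 13 (E)-1-[2-hydroxy-4-(methoxymethoxy)phenyl]-3-[4-methoxy-2,3-bis(methoxymethoxy)-5-(2-methylbut-3-en-2-yl)phenyl]prop-2-en-1-one, via aldol adduct 12 (not isolated)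
Conditions: KOH (50 % aq), EtOH, rt, N2
Reagents that add atoms: none
Why: Claisen–Schmidt condensation (aldol addition of the methyl ketone enolate to the non-enolisable aldehyde, then E1cB dehydration of 12) should give the thermodynamically favoured E-enone, and MOM ethers and the isolated alkene are stable to aqueous KOH.

**Step 7**
Reactants: 13 (E)-1-[2-hydroxy-4-(methoxymethoxy)phenyl]-3-[4-methoxy-2,3-bis(methoxymethoxy)-5-(2-methylbut-3-en-2-yl)phenyl]prop-2-en-1-one
Product: 16 3-[2,3-dihydroxy-4-methoxy-5-(2-methylbut-3-en-2-yl)phenyl]-7-hydroxy-4H-chromen-4-one (target), via dimethyl acetal 14 (not isolated), via tris-MOM isoflavone 15 (not isolated)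
Conditions: PhI(OH)OTs (1.1 equiv), MeOH/HC(OMe)3 3:1, 0 °C to rt; Me2S (destroys residual oxidant); then 1.25 M HCl in MeOH, 45 °C, N2
Reagents that add atoms: none
Why: Electrophilic PhI(OH)OTs should be taken up at Cα of the enone while methanol adds to the benzylic Cβ, and departure of iodobenzene from Cα is assisted by ring B, whose C1' bridges Cα and Cβ as a phenonium ion stabilised by the para C4'-methoxy and ortho C2'-oxygen, so that the aryl group ends on Cα (the C3–C1' bond) and the Cβ oxocarbenium ion is trapped as dimethyl acetal 14. The closest known reaction type is the hypervalent-iodine (or thallium(III)) mediated oxidative 1,2-aryl migration of 2'-hydroxychalcones to isoflavones, the laboratory counterpart of the biosynthetic flavanone-to-isoflavone aryl shift. Methanolic HCl then ionises the acetal, the free ring-A phenol adds to the oxocarbenium carbon in a 6-exo-trig closure, loss of methanol gives the 4-pyranone ring of 15, and the three MOM ethers are finally methanolysed to the target. No stereocentre persists: the racemic centre of 14 becomes the sp2 carbon C3 and the E-alkene of 13 is consumed. The step needs chemoselectivity for the enone over the vinyl group and the aryl ethers, which should be secured by the donor-activated β-aryl enone reacting far faster than a monosubstituted alkene shielded by a quaternary carbon, by using 1.1 equiv of oxidant at 0 °C with the excess destroyed before heating, and by keeping every ring-B oxygen capped while I(III) is present. It also needs six-membered closure through the ring-A oxygen rather than five-membered closure through O-2', which should follow from the ring-A hydroxyl being free from the start whereas O-2' is unmasked only in the slower MOM methanolysis.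

**Compound list**
1 | 2,3,4-trihydroxybenzaldehyde | O=Cc1ccc(O)c(O)c1O | starting material
2 | prenyl bromide (1-bromo-3-methylbut-2-ene) | CC(C)=CCBr | starting material
3 | 2,3-dihydroxy-4-[(3-methylbut-2-en-1-yl)oxy]benzaldehyde | O=Cc1ccc(OCC=C(C)C)c(O)c1O | intermediate
4 | chloromethyl methyl ether (MOMCl) | COCCl | starting material
5 | 2,3-bis(methoxymethoxy)-4-[(3-methylbut-2-en-1-yl)oxy]benzaldehyde | O=Cc1ccc(OCC=C(C)C)c(OCOC)c1OCOC | intermediate
6 | 5,6-bis(methoxymethoxy)-3-(2-methylbut-3-en-2-yl)-4-oxocyclohexa-1,5-diene-1-carbaldehyde (Claisen dienone, racemic, not isolated) | O=CC1=CC(C(C)(C)C=C)C(=O)C(OCOC)=C1OCOC | intermediate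
7 | 4-hydroxy-2,3-bis(methoxymethoxy)-5-(2-methylbut-3-en-2-yl)benzaldehyde | O=Cc1cc(C(C)(C)C=C)c(O)c(OCOC)c1OCOC | intermediate
8 | iodomethane | CI | starting material
9 | 4-methoxy-2,3-bis(methoxymethoxy)-5-(2-methylbut-3-en-2-yl)benzaldehyde | O=Cc1cc(C(C)(C)C=C)c(OC)c(OCOC)c1OCOC | intermediate
10 | 2,4-dihydroxyacetophenone | CC(=O)c1ccc(O)cc1O | starting material
11 | 1-[2-hydroxy-4-(methoxymethoxy)phenyl]ethan-1-one | CC(=O)c1ccc(OCOC)cc1O | intermediate
12 | 3-hydroxy-1-[2-hydroxy-4-(methoxymethoxy)phenyl]-3-[4-methoxy-2,3-bis(methoxymethoxy)-5-(2-methylbut-3-en-2-yl)phenyl]propan-1-one (aldol adduct, racemic, not isolated) | COCOc1ccc(C(=O)CC(O)c2cc(C(C)(C)C=C)c(OC)c(OCOC)c2OCOC)c(O)c1 | intermediate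
13 | (E)-1-[2-hydroxy-4-(methoxymethoxy)phenyl]-3-[4-methoxy-2,3-bis(methoxymethoxy)-5-(2-methylbut-3-en-2-yl)phenyl]prop-2-en-1-one | COCOc1ccc(C(=O)/C=C/c2cc(C(C)(C)C=C)c(OC)c(OCOC)c2OCOC)c(O)c1 | intermediate
14 | 1-[2-hydroxy-4-(methoxymethoxy)phenyl]-3,3-dimethoxy-2-[4-methoxy-2,3-bis(methoxymethoxy)-5-(2-methylbut-3-en-2-yl)phenyl]propan-1-one (dimethyl acetal, racemic, not isolated) | COCOc1ccc(C(=O)C(C(OC)OC)c2cc(C(C)(C)C=C)c(OC)c(OCOC)c2OCOC)c(O)c1 | intermediate
15 | 7-(methoxymethoxy)-3-[4-methoxy-2,3-bis(methoxymethoxy)-5-(2-methylbut-3-en-2-yl)phenyl]-4H-chromen-4-one (tris-MOM isoflavone, not isolated) | COCOc1ccc2c(c1)occ(-c1cc(C(C)(C)C=C)c(OC)c(OCOC)c1OCOC)c2=O | intermediate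
16 | 3-[2,3-dihydroxy-4-methoxy-5-(2-methylbut-3-en-2-yl)phenyl]-7-hydroxy-4H-chromen-4-one | C=CC(C)(C)c1cc(-c2coc3cc(O)ccc3c2=O)c(O)c(O)c1OC | target

**Totals**
Total step count: 7. Longest linear sequence: 6 steps (steps 1, 2, 3, 4, 6, 7); step 5 is the one-step side branch.

**Steps most likely to fail**

Step 7. What may go wrong: attack of the iodine(III) electrophile on the vinyl group, premature loss of MOM groups followed by oxidation of the unmasked phenols, or closure through the ring-B oxygen instead of the ring-A oxygen. The fallback forms the same C3–C1' bond by cross-coupling, without any electrophilic oxidant. It sets out from acetophenone 11 and aldehyde 9 and comes back at the protected isoflavone 15, which is then unmasked with methanolic HCl as in the second stage of step 7.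
- Acetophenone 11 would be condensed with DMF dimethyl acetal (toluene, 90 °C) to (E)-3-(dimethylamino)-1-[2-hydroxy-4-(methoxymethoxy)phenyl]prop-2-en-1-one F1.
- Iodine (CHCl3, pyridine, rt) would close F1 to 3-iodo-7-(methoxymethoxy)-4H-chromen-4-one F2.
- Aldehyde 9 would undergo a Dakin-type Baeyer–Villiger oxidation (mCPBA, NaHCO3, CH2Cl2, 0 °C, where the electron-rich aldehyde should react faster than a monosubstituted alkene; then K2CO3, MeOH) to 4-methoxy-2,3-bis(methoxymethoxy)-5-(2-methylbut-3-en-2-yl)phenol F3.
- F3 would be converted into the aryl triflate F4 (PhNTf2, Cs2CO3, MeCN) and borylated (B2pin2, PdCl2(dppf), KOAc, dioxane, 85 °C) to the aryl pinacol boronate F5.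
- Suzuki–Miyaura coupling of F5 with F2 (Pd(OAc)2/SPhos, K3PO4, dioxane/H2O, 80 °C) should give 15.

Step 3. What may go wrong: ionisation of the prenyl ether with 1,3-shift to the linear prenyl isomer, abnormal Claisen rearrangement of the side chain, or ring closure of the new phenol onto the alkene. The fallback installs the 1,1-dimethylallyl group by cross-coupling instead of by sigmatropic shift. It sets out from 1 and comes back at aldehyde 9.
- Selective 4-O-methylation of 1 (MeI, Li2CO3, DMF) would give 2,3-dihydroxy-4-methoxybenzaldehyde F6, which is also an article of commerce.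
- MOMCl 4 with NaH in DMF would give 4-methoxy-2,3-bis(methoxymethoxy)benzaldehyde F7.
- NBS in MeCN should brominate C5 (ortho to OMe, para to the C2 oxygen, meta to the formyl group) to give 5-bromo-4-methoxy-2,3-bis(methoxymethoxy)benzaldehyde F8.
- A ligand-controlled, γ-selective Suzuki–Miyaura coupling of F8 with prenylboronic acid pinacol ester (Pd/bulky biarylphosphine, aq. K3PO4, THF, 40–70 °C) should deliver the branched product 9 directly.

Step 1. What may go wrong: poor site selectivity (alkylation at O-3 or over-alkylation) in the mono-etherification of the triol. The fallback uses temporary masking of the catechol. It sets out from 1 and comes back at 3.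
- Borax in aqueous NaOH would tie O-2 and O-3 into the cyclic borate complex F9, leaving the C4 phenoxide as the only alkylatable oxygen.
- Alkylation with prenyl bromide 2 under phase transfer (Bu4NBr, CH2Cl2/H2O, rt) and acidic work-up, which hydrolyses the borate, should give 3.

**Further compounds**
F1 | step 7 | (E)-3-(dimethylamino)-1-[2-hydroxy-4-(methoxymethoxy)phenyl]prop-2-en-1-one | COCOc1ccc(C(=O)/C=C/N(C)C)c(O)c1
F2 | step 7 | 3-iodo-7-(methoxymethoxy)-4H-chromen-4-one | COCOc1ccc2c(c1)occ(I)c2=O
F3 | step 7 | 4-methoxy-2,3-bis(methoxymethoxy)-5-(2-methylbut-3-en-2-yl)phenol | Oc1cc(C(C)(C)C=C)c(OC)c(OCOC)c1OCOC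
F4 | step 7 | 4-methoxy-2,3-bis(methoxymethoxy)-5-(2-methylbut-3-en-2-yl)phenyl trifluoromethanesulfonate | O=S(=O)(Oc1cc(C(C)(C)C=C)c(OC)c(OCOC)c1OCOC)C(F)(F)F
F5 | step 7 | 2-[4-methoxy-2,3-bis(methoxymethoxy)-5-(2-methylbut-3-en-2-yl)phenyl]-4,4,5,5-tetramethyl-1,3,2-dioxaborolane | CC1(C)OB(c2cc(C(C)(C)C=C)c(OC)c(OCOC)c2OCOC)OC1(C)C
F6 | step 3 | 2,3-dihydroxy-4-methoxybenzaldehyde | COc1ccc(C=O)c(O)c1O
F7 | step 3 | 4-methoxy-2,3-bis(methoxymethoxy)benzaldehyde | COCOc1c(C=O)ccc(OC)c1OCOC
F8 | step 3 | 5-bromo-4-methoxy-2,3-bis(methoxymethoxy)benzaldehyde | COCOc1c(C=O)cc(Br)c(OC)c1OCOC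
F9 | step 1 | sodium 2,3-O-borate complex of 2,3,4-trihydroxybenzaldehyde | [Na+].O=Cc1ccc(O)c2O[B-](O)(O)Oc12
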